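## The problem

The target is a tridepside. Three orsellinic-acid-type rings are joined head to tail by two aryl ester bonds: O4 of ring B carries the carboxyl of ring A, O4 of ring C carries the carboxyl of ring B, and the carboxyl of ring C is free. There is no stereocentre, so the task is regiochemical. Each ring has a chelated O2 and a non-chelated O4, and only O4 of rings B and C may be acylated. Ring A has a third oxygen at C5, which bears the only acetate and sits next to the free O4 hydroxyl.

The fragile groups are the aryl acetate (lost or shifted to O4 by base or nucleophiles), the two depside esters (open to transesterification and hydrolysis) and the salicylic-type acid of ring C (prone to decarboxylation). Once the first depside bond exists, saponification and strongly basic reagents are excluded; protecting groups must leave by fluoride, Lewis acid or hydrogenolysis.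

The feature that invites a ring synthesis is ring C. Its C3, C4, C5 and C6 carry H, O, H and CH3, the same as C3 to C6 of 4-hydroxy-6-methyl-2-pyrone. Only C1 (carboxyl) and C2 (oxygen) are missing, and these are the two carbons of a 3-alkoxypropynoate. A ring C made this way arrives with O2 and O4 already in different protected states.

## Retrosynthesis

**Deprotection.** Target 24 is traced to tridepside 23, in which ring A carries two benzyl ethers, ring C a benzyl ester and an O2 methyl ether, and the acetate is already in place. Only C–O bonds of protecting groups are cut. All four sit on oxygens that BCl3 attacks (benzyl groups, and a methyl ether chelated to the neighbouring ester), so one Lewis-acid operation should finish the synthesis without base.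

**Depside bond B–C.** Tridepside 23 is cut at the ester between the ring B carboxyl and O4 of ring C, giving acid 22 and phenol 11. This bond is made last because 11 has exactly one free hydroxyl and so needs no selectivity. The other order (ring A onto a ring B–ring C phenol) would require a protecting group on O4 of ring B. The chelated O2–H of 22 is left free.

**Ring C monomer.** Phenol 11 comes from silyl ether 10 by Si–O cleavage. Compound 10 is a benzene with O2 as methyl ether, O4 as silyl ether and the carboxyl as benzyl ester, three groups removable independently.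

**Ring C (key disconnection).** Bonds C2–C3 and C1–C6 of ring C are cut, with formal return of CO2 across C3 and C6. This leads to silyloxypyrone 2 and ynoate 8 through the bridged lactone 9. Compared with functionalising an existing arene, this makes the substitution pattern a consequence of the two reaction partners, and it delivers O2/O4 differentiation at once. The forward reaction must be regioselective and must tolerate a donor-substituted alkyne.

**Precursors of the key step.** Pyrone 2 is the silyl derivative of triacetic acid lactone 1. Ynoate 8 is cut at the alkyne–carboxyl bond to methoxyacetylene 5 and benzyl chloroformate 6. Alkyne 5 comes from chloroacetaldehyde dimethyl acetal 3 by double elimination via its sodium salt 4; its lithium salt 7 is the species acylated. A methyl ynol ether is chosen because it cannot lose a ketene by retro-ene reaction and has no benzyl group to migrate at the cycloaddition temperature.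

**Ring A–ring B acid.** Acid 22 is traced to aldehyde 21 (change of oxidation level only), and 21 is cut at the depside bond to acid 19 and 2,4-dihydroxy-6-methylbenzaldehyde 12. Using the formyl group of 12 as a latent carboxyl avoids an orthogonal ester on ring B. The chelated O2–H of 12 leaves O4 as the only acylation site.

**Ring A.** Acid 19 comes from aldehyde 18, and 18 from aryl acetate 16 by cutting the C1–CHO bond (formylation via iminium salt 17). Acetate 16 comes from phenol 15, and 15 from aldehyde 13 by exchanging the formyl carbon for oxygen (Baeyer–Villiger/Dakin via formate 14). Aldehyde 13 is the dibenzyl ether of 12. The two positions flanking the methyl group of the orcinol core are thus used in turn, first for the C5 oxygen and then for the carboxyl, so one commercial compound (12) supplies both ring A and ring B.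

## Roads not taken

**Alternative 1:** Ring A would be cut at C1–C2 and traced to the racemic cyclobutenone A2, assembled from a semisquarate and an alkenyl metal reagent. On heating, A2 should open to a dienylketene, close by 6π electrocyclisation and enolise to benzoate A1 (Moore-type ring expansion).
- Merits: A1 has its three oxygens in three different states by construction (O2 free, O4 benzyl, O5 acetyl), and no electrophilic substitution on a crowded arene is needed. In this respect it is better than the chosen plan, whose ring A rests on the regiochemistry of one formylation (step 9).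
- Weak points: A2 needs a β-metalated crotonate carrying a tert-butyl ester and its regioselective addition to an unsymmetrical cyclobutenedione. The tertiary allylic acetate in A2 can ionise. The four-carbon building block is costly.
- Comparison: it addresses only ring A, so the two depside couplings and the differentiation of O2 and O4 on ring C remain as in the chosen plan. The chosen plan reaches ring A by five routine operations from a cheap aldehyde and spends its ring construction on ring C, where it also delivers the O2/O4 differentiation.

**Alternative 2:** The depside bond A–B and bond C1–C6 of ring A would be cut together. Heating dioxinone A5 with benzyl lecanorate A4 should release an acylketene that acylates O4 of ring B. The resulting aryl trioxooctanoate would close by aldol condensation and aromatise to A3, the benzyl ester of the target.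
- Merits: this is the shortest and most convergent road. Ring A needs no protecting group, A4 is two or three steps from orsellinic acid, and the last step would be hydrogenolysis of a single benzyl ester, which is milder than the BCl3 step of the chosen plan. On step count and endgame mildness it is superior.
- Weak points: A5 has an acetoxy group on a carbon between two ketones, where acyl shift to an enol oxygen, deacetylation and retro-Claisen cleavage are all easy. The open-chain aryl ester is an activated ester, so closure through oxygen to a 4-hydroxypyrone with expulsion of the phenol competes with the aldol. The conditions that drive aromatisation are the ones the acetate and the depside bonds tolerate least.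
- Comparison: all the risk falls on one late step with the most valuable material. The chosen plan forms every bond between stable aromatic partners and places the acetate on a robust arene early.

**Alternative 3:** Ring B would be cut at C2–C3, C4–C5 and C1–C2. Photochemical Wolff rearrangement of diazo ketone A8, which already carries ring C as its aryl ester, gives a vinylketene. This combines with siloxyalkyne A7 by (2+2) cycloaddition, 4π opening and 6π closure to give A6 (Danheiser benzannulation).
- Merits: regiochemistry is fixed by the mechanism. A6 has O2 of ring B free and chelated and O4 silylated, the differentiation needed to attach ring A, and the B–C depside bond is already present. Benzannulation with siloxyalkynes is established chemistry, so precedent for the ring-forming event is stronger than for the cycloaddition chosen here.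
- Weak points: ring B is the plain orsellinate ring, which the chosen route takes from commercial aldehyde 12 at no cost in steps. A8 needs several steps and holds a diazo ketone next to an electron-poor alkene. A photochemical step and a sensitive alkyne are required. Ring A must still be made and attached.
- Comparison: both plans build a simple orsellinate ring from non-aromatic precursors. The chosen plan offers in return two commercial precursors, three steps to the cycloaddition partners, and no diazo or photochemical chemistry.

Key step: step 4

Assumptions: rings A and B are both drawn from commercial 2,4-dihydroxy-6-methylbenzaldehyde 12, whose formyl group serves once as a leaving carbon (ring A, C5 oxygen) and once as a latent carboxyl (ring B). Locants on each ring count from the carboxyl-bearing carbon as C1. Intermediate 9 is chiral and racemic; one enantiomer is drawn, and both centres vanish in the same step.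

## Route

Step 1
Reactants: 1 4-hydroxy-6-methyl-2H-pyran-2-one (triacetic acid lactone)
Product: 2 4-(tert-butyldimethylsilyloxy)-6-methyl-2H-pyran-2-one
Conditions: TBSCl, imidazole, CH2Cl2, 0 °C to rt; non-aqueous work-up (filtration, evaporation, short-path distillation)
Reagents that add atoms: tert-butyldimethylsilyl chloride, CC(C)(C)[Si](C)(C)Cl
Why: O-silylation of the acidic vinylogous-acid hydroxyl; the 4-silyloxy-2-pyrone keeps the conjugated lactone and is the expected tautomer, and because it behaves like a silyl ester it is isolated without water.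

Step 2
Reactants: 3 chloroacetaldehyde dimethyl acetal
Product: 5 methoxyacetylene (methoxyethyne), via sodium methoxyacetylide 4 (not isolated)
Conditions: NaNH2 (3 equiv), liquid NH3, −33 °C; NH3 evaporated; saturated aqueous NaCl, −70 °C to rt, product distilled into a cold trap and kept as a THF solution
Reagents that add atoms: none
Why: Twofold base-induced elimination (HCl, then methanol) with deprotonation of the resulting alkynyl ether is the classical route from chloroacetaldehyde acetals to alkoxyacetylenes; protonation on quench releases the volatile alkyne.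

Step 3
Reactants: 5 methoxyacetylene; 6 benzyl chloroformate
Product: 8 benzyl 3-methoxyprop-2-ynoate, via lithium methoxyacetylide 7 (not isolated)
Conditions: n-BuLi, THF, −78 °C; solution cannulated into 6 (1.2 equiv), THF, −78 °C; pH 7 buffer work-up, neutral alumina
Reagents that add atoms: none
Why: C-acylation of a lithium acetylide with a chloroformate; inverse addition keeps the ynoate away from excess acetylide, and neutral work-up avoids hydration of the ynol ether to a malonate.

Step 4
Reactants: 2 4-(tert-butyldimethylsilyloxy)-6-methyl-2H-pyran-2-one (2 equiv); 8 benzyl 3-methoxyprop-2-ynoate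
Product: 10 benzyl 4-(tert-butyldimethylsilyloxy)-2-methoxy-6-methylbenzoate, via bridged bicyclic lactone 9 (not isolated)
Conditions: PhMe (dry, degassed), BHT (cat.), sealed tube, 150–170 °C
Reagents that add atoms: none
Why: Proposed new method: thermal (4+2) cycloadditions of 4-alkoxy- and 4-silyloxy-6-methyl-2-pyrones with propiolates and acetylenedicarboxylates followed by loss of CO2 are the closest known reaction type, but a 3-alkoxypropynoate has not been used as the 2π partner; the reasoning is that this alkyne is still polarised in the sense the pyrone needs. Pyrone 2 reacts as the diene C3=C4–C5=C6; C3 is the β-carbon of the silyl enol ether and the vinylogous terminus of the ring-oxygen enol ether, hence the most nucleophilic carbon, while C6 is the electrophilic δ-position of the unsaturated lactone. In 8 the methoxy-bearing β-carbon is the acceptor position of the ynoate and the α-carbon holds the donor-induced electron density, so C3 of 2 should bond to the β-carbon and C6 to the α-carbon in a concerted, probably asynchronous, suprafacial cycloaddition that closes the six-membered carbocycle (ring C bonds C2–C3 and C1–C6) in one event. Lactone 9 then loses CO2 by retro-(4+2) fragmentation, which is irreversible and gives arene 10 at the benzoate oxidation level without an oxidant. The two bridgehead centres of 9 are tied together by the bicycle, form as a racemate and vanish with the CO2, so no stereocontrol is needed. The selectivity required is regiochemical (methoxy next to the carboxyl, silyloxy para to it); it is secured by the matched donor–acceptor polarisation of both partners and agrees with the usual para orientation of 2-donor dienes. The methyl ynol ether has no β-hydrogen for retro-ene loss of a ketene and no benzyl group for a sigmatropic shift at this temperature.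

Step 5
Reactants: 10 benzyl 4-(tert-butyldimethylsilyloxy)-2-methoxy-6-methylbenzoate
Product: 11 benzyl 4-hydroxy-2-methoxy-6-methylbenzoate
Conditions: TBAF, AcOH, THF, 0 °C
Reagents that add atoms: none
Why: Fluoride cleavage of an aryl silyl ether; acetic acid buffers the phenoxide, and the methyl ether and benzyl ester are inert, so O4 alone becomes free.

Step 6
Reactants: 12 2,4-dihydroxy-6-methylbenzaldehyde
Product: 13 2,4-bis(benzyloxy)-6-methylbenzaldehyde
Conditions: BnBr (2.5 equiv), K2CO3, DMF, 60 °C
Reagents that add atoms: benzyl bromide, BrCc1ccccc1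
Why: Williamson etherification of both phenols; the chelated O2–H needs the excess reagent and warming.

Step 7
Reactants: 13 2,4-bis(benzyloxy)-6-methylbenzaldehyde
Product: 15 2,4-bis(benzyloxy)-6-methylphenol, via aryl formate 14 (not isolated)
Conditions: mCPBA, CH2Cl2, 0 °C to rt; then K2CO3 (cat.), MeOH, rt, under argon
Reagents that add atoms: 3-chloroperoxybenzoic acid, O=C(OO)c1cccc(Cl)c1
Why: Baeyer–Villiger (Dakin-type) oxidation; the ortho- and para-alkoxy groups make the aryl group migrate in preference to hydrogen, and mild methanolysis of the formate gives the phenol that becomes O5 of ring A.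

Step 8
Reactants: 15 2,4-bis(benzyloxy)-6-methylphenol
Product: 16 2,4-bis(benzyloxy)-6-methylphenyl acetate
Conditions: Ac2O, pyridine, DMAP (cat.), CH2Cl2, rt
Reagents that add atoms: acetic anhydride, CC(=O)OC(C)=O
Why: Standard O-acetylation; it installs the acetate of the target while this is the only free hydroxyl and protects the oxidation-prone phenol.

Step 9
Reactants: 16 2,4-bis(benzyloxy)-6-methylphenyl acetate
Product: 18 5-acetoxy-2,4-bis(benzyloxy)-6-methylbenzaldehyde, via aryl iminium salt 17 (not isolated)
Conditions: POCl3, DMF, 0 °C to 70 °C; then aqueous NaOAc, rt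
Reagents that add atoms: N,N-dimethylformamide, CN(C)C=O; water, O
Why: Vilsmeier–Haack formylation; attack should occur para to one benzyloxy group and ortho to the other, next to the methyl group, as is usual for 3,5-dialkoxytoluenes, and not at the position between the two ethers.

Step 10
Reactants: 18 5-acetoxy-2,4-bis(benzyloxy)-6-methylbenzaldehyde
Product: 19 5-acetoxy-2,4-bis(benzyloxy)-6-methylbenzoic acid
Conditions: NaClO2, NaH2PO4, 2-methyl-2-butene, t-BuOH/THF/H2O, rt
Reagents that add atoms: sodium chlorite, [Na+].[O-]Cl=O
Why: Pinnick oxidation, suited to hindered aldehydes; the weakly acidic medium spares the acetate and the alkene scavenger protects the electron-rich ring from chlorination.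

Step 11
Reactants: 19 5-acetoxy-2,4-bis(benzyloxy)-6-methylbenzoic acid; 12 2,4-dihydroxy-6-methylbenzaldehyde
Product: 21 4-formyl-3-hydroxy-5-methylphenyl 5-acetoxy-2,4-bis(benzyloxy)-6-methylbenzoate, via mixed trifluoroacetic anhydride 20 (not isolated)
Conditions: TFAA, PhMe, rt
Reagents that add atoms: none
Why: Mixed-anhydride esterification as used for depsides; the di-ortho-substituted, electron-rich aroyl trifluoroacetate acylates the free O4–H of 12, while the O2–H hydrogen-bonded to the formyl group stays unreacted, and no base touches the acetate.

Step 12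
Reactants: 21 4-formyl-3-hydroxy-5-methylphenyl 5-acetoxy-2,4-bis(benzyloxy)-6-methylbenzoate
Product: 22 4-{[5-acetoxy-2,4-bis(benzyloxy)-6-methylbenzoyl]oxy}-2-hydroxy-6-methylbenzoic acid
Conditions: NaClO2, NaH2PO4, 2-methyl-2-butene (large excess), t-BuOH/THF/H2O, rt
Reagents that add atoms: sodium chlorite, [Na+].[O-]Cl=O
Why: Pinnick oxidation turns the latent carboxyl of ring B into the acid under conditions that leave the depside ester, the acetate and the benzyl ethers intact.

Step 13
Reactants: 22 4-{[5-acetoxy-2,4-bis(benzyloxy)-6-methylbenzoyl]oxy}-2-hydroxy-6-methylbenzoic acid; 11 benzyl 4-hydroxy-2-methoxy-6-methylbenzoate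
Product: 23 benzyl 4-{[4-({5-acetoxy-2,4-bis(benzyloxy)-6-methylbenzoyl}oxy)-2-hydroxy-6-methylbenzoyl]oxy}-2-methoxy-6-methylbenzoate
Conditions: DCC, CH2Cl2/PhMe, 0 °C to rt
Reagents that add atoms: none
Why: Carbodiimide esterification of an ortho-hydroxybenzoic acid with a phenol, the classical neutral depside coupling; the chelated O2–H of 22 is a poor nucleophile and 11 offers a single hydroxyl.

Step 14
Reactants: 23 benzyl 4-{[4-({5-acetoxy-2,4-bis(benzyloxy)-6-methylbenzoyl}oxy)-2-hydroxy-6-methylbenzoyl]oxy}-2-methoxy-6-methylbenzoate
Product: 24 4-{[4-({5-acetoxy-2,4-dihydroxy-6-methylbenzoyl}oxy)-2-hydroxy-6-methylbenzoyl]oxy}-2-hydroxy-6-methylbenzoic acid (target)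
Conditions: BCl3 (excess), pentamethylbenzene, CH2Cl2, −78 °C to 0 °C; then H2O/THF, 0 °C
Reagents that add atoms: none
Why: Lewis-acid dealkylation: BCl3 with a cation scavenger cleaves the two benzyl ethers and the benzyl ester, and chelation to the ring C ester carbonyl directs cleavage of the ortho methyl ether; aryl esters have no alkyl–oxygen bond to break, and the cold acidic quench avoids acetyl migration.

## Compound list

1 | 4-hydroxy-6-methyl-2H-pyran-2-one (triacetic acid lactone) | Cc1cc(O)cc(=O)o1 | starting material
2 | 4-(tert-butyldimethylsilyloxy)-6-methyl-2H-pyran-2-one | Cc1cc(O[Si](C)(C)C(C)(C)C)cc(=O)o1 | intermediate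
3 | chloroacetaldehyde dimethyl acetal | COC(CCl)OC | starting material
4 | sodium methoxyacetylide (not isolated) | [Na+].[C-]#COC | intermediate
5 | methoxyacetylene (methoxyethyne) | C#COC | intermediate
6 | benzyl chloroformate | O=C(Cl)OCc1ccccc1 | starting material
7 | lithium methoxyacetylide (not isolated) | [Li+].[C-]#COC | intermediate
8 | benzyl 3-methoxyprop-2-ynoate | COC#CC(=O)OCc1ccccc1 | intermediate
9 | benzyl 8-(tert-butyldimethylsilyloxy)-5-methoxy-1-methyl-3-oxo-2-oxabicyclo[2.2.2]octa-5,7-diene-6-carboxylate (racemic, one enantiomer drawn; not isolated) | C[C@@]12OC(=O)[C@@H](C(O[Si](C)(C)C(C)(C)C)=C1)C(OC)=C2C(=O)OCc1ccccc1 | intermediate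
10 | benzyl 4-(tert-butyldimethylsilyloxy)-2-methoxy-6-methylbenzoate | COc1cc(O[Si](C)(C)C(C)(C)C)cc(C)c1C(=O)OCc1ccccc1 | intermediate
11 | benzyl 4-hydroxy-2-methoxy-6-methylbenzoate | COc1cc(O)cc(C)c1C(=O)OCc1ccccc1 | intermediate
12 | 2,4-dihydroxy-6-methylbenzaldehyde | Cc1cc(O)cc(O)c1C=O | starting material
13 | 2,4-bis(benzyloxy)-6-methylbenzaldehyde | Cc1cc(OCc2ccccc2)cc(OCc2ccccc2)c1C=O | intermediate
14 | 2,4-bis(benzyloxy)-6-methylphenyl formate (not isolated) | Cc1cc(OCc2ccccc2)cc(OCc2ccccc2)c1OC=O | intermediate
15 | 2,4-bis(benzyloxy)-6-methylphenol | Cc1cc(OCc2ccccc2)cc(OCc2ccccc2)c1O | intermediate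
16 | 2,4-bis(benzyloxy)-6-methylphenyl acetate | CC(=O)Oc1c(C)cc(OCc2ccccc2)cc1OCc1ccccc1 | intermediate
17 | N-{[5-acetoxy-2,4-bis(benzyloxy)-6-methylphenyl]methylidene}-N-methylmethanaminium dichlorophosphate (not isolated) | CC(=O)Oc1c(C)c(C=[N+](C)C)c(OCc2ccccc2)cc1OCc1ccccc1.[O-]P(=O)(Cl)Cl | intermediate
18 | 5-acetoxy-2,4-bis(benzyloxy)-6-methylbenzaldehyde | CC(=O)Oc1c(C)c(C=O)c(OCc2ccccc2)cc1OCc1ccccc1 | intermediate
19 | 5-acetoxy-2,4-bis(benzyloxy)-6-methylbenzoic acid | CC(=O)Oc1c(C)c(C(=O)O)c(OCc2ccccc2)cc1OCc1ccccc1 | intermediate
20 | 5-acetoxy-2,4-bis(benzyloxy)-6-methylbenzoic trifluoroacetic anhydride (not isolated) | CC(=O)Oc1c(C)c(C(=O)OC(=O)C(F)(F)F)c(OCc2ccccc2)cc1OCc1ccccc1 | intermediate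
21 | 4-formyl-3-hydroxy-5-methylphenyl 5-acetoxy-2,4-bis(benzyloxy)-6-methylbenzoate | CC(=O)Oc1c(C)c(C(=O)Oc2cc(C)c(C=O)c(O)c2)c(OCc2ccccc2)cc1OCc1ccccc1 | intermediate
22 | 4-{[5-acetoxy-2,4-bis(benzyloxy)-6-methylbenzoyl]oxy}-2-hydroxy-6-methylbenzoic acid | CC(=O)Oc1c(C)c(C(=O)Oc2cc(C)c(C(=O)O)c(O)c2)c(OCc2ccccc2)cc1OCc1ccccc1 | intermediate
23 | benzyl 4-{[4-({5-acetoxy-2,4-bis(benzyloxy)-6-methylbenzoyl}oxy)-2-hydroxy-6-methylbenzoyl]oxy}-2-methoxy-6-methylbenzoate | CC(=O)Oc1c(C)c(C(=O)Oc2cc(C)c(C(=O)Oc3cc(C)c(C(=O)OCc4ccccc4)c(OC)c3)c(O)c2)c(OCc2ccccc2)cc1OCc1ccccc1 | intermediate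
24 | 4-{[4-({5-acetoxy-2,4-dihydroxy-6-methylbenzoyl}oxy)-2-hydroxy-6-methylbenzoyl]oxy}-2-hydroxy-6-methylbenzoic acid (CNP0154030.0) | CC(=O)Oc1c(O)cc(O)c(C(=O)Oc2cc(C)c(C(=O)Oc3cc(C)c(C(=O)O)c(O)c3)c(O)c2)c1C | target

## Step count and risks

Total: 14 steps. Longest linear sequence: 9 steps (steps 6 to 14, from 12 to 24). The ring C branch (steps 2 to 5, then 13 and 14) is 6 steps.

**Step 4 (key step, proposed new method).**
- What may go wrong: the donor substituent makes the alkyne a weaker 2π partner, so the cycloaddition may be too slow. Thermal oligomerisation of 8 or loss of the silyl group from 2 could then outpace it, and partial erosion of regiochemistry cannot be excluded.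
- Fallback by known chemistry, from 12 to 10: selective silylation of the non-chelated O4–H (TBSCl, imidazole, CH2Cl2, 0 °C) should give 4-(tert-butyldimethylsilyloxy)-2-hydroxy-6-methylbenzaldehyde F1. Neutral Mitsunobu O-methylation of the chelated hydroxyl (MeOH, PPh3, DIAD) gives 4-(tert-butyldimethylsilyloxy)-2-methoxy-6-methylbenzaldehyde F2. Pinnick oxidation gives 4-(tert-butyldimethylsilyloxy)-2-methoxy-6-methylbenzoic acid F3, and carboxylate alkylation (BnBr, KHCO3, DMF) returns to 10. This abandons the ring construction but keeps everything after step 4 unchanged.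

**Step 14.**
- What may go wrong: loss of the C5 acetate or its shift to the neighbouring O4 while that oxygen is boron-bound; cleavage of a depside bond on prolonged exposure; incomplete removal of the benzyl ester.
- Fallback, from 11 to 24, in which no Lewis acid meets the acetate or a depside bond: exhaustive BCl3 treatment of 11 (with pentamethylbenzene, 0 °C to rt) removes the methyl ether and the benzyl ester and gives orsellinic acid F4. BnBr with KHCO3 in DMF gives benzyl orsellinate F5. DCC coupling of F5 with 22 occurs at the non-chelated O4–H and gives benzyl 4-{[4-({5-acetoxy-2,4-bis(benzyloxy)-6-methylbenzoyl}oxy)-2-hydroxy-6-methylbenzoyl]oxy}-2-hydroxy-6-methylbenzoate F6. Hydrogenolysis (H2, 10% Pd/C, EtOAc) removes all three benzyl groups and gives 24. This gives up the O2/O4 differentiation delivered by the cycloaddition and relies on hydrogen bonding instead.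

**Step 13.**
- What may go wrong: the hindered O-acylisourea of 22 may rearrange to the N-acylurea faster than the phenol attacks, or the free ortho hydroxyl may take part in self-acylation.
- Fallback, from 21 to 24: Mitsunobu benzylation of the chelated hydroxyl (BnOH, PPh3, DIAD) gives 3-(benzyloxy)-4-formyl-5-methylphenyl 5-acetoxy-2,4-bis(benzyloxy)-6-methylbenzoate F7. Pinnick oxidation gives 4-{[5-acetoxy-2,4-bis(benzyloxy)-6-methylbenzoyl]oxy}-2-(benzyloxy)-6-methylbenzoic acid F8. This fully protected acid couples with 11 through its mixed trifluoroacetic anhydride (TFAA, PhMe) to give benzyl 4-{[4-({5-acetoxy-2,4-bis(benzyloxy)-6-methylbenzoyl}oxy)-2-(benzyloxy)-6-methylbenzoyl]oxy}-2-methoxy-6-methylbenzoate F9. The conditions of step 14 then convert F9 into 24.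

**Step 9.**
- What may go wrong: slow substitution at a position flanked by methyl and benzyloxy on an acetoxy-deactivated ring, or competing attack at the position between the two ethers.
- Fallback, from 15 to 19, with a smaller electrophile and a carboxylation in place of formylation and oxidation: bromination of 15 (NBS, CH2Cl2, −78 °C to 0 °C) gives 4,6-bis(benzyloxy)-3-bromo-2-methylphenol F10. Deprotonation and bromine–lithium exchange (n-BuLi, 2.2 equiv, THF, −78 °C) followed by CO2 gives 2,4-bis(benzyloxy)-5-hydroxy-6-methylbenzoic acid F11. Acetylation (Ac2O, pyridine, aqueous work-up) gives 19.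

## Further compounds

F1 | step 4 | 4-(tert-butyldimethylsilyloxy)-2-hydroxy-6-methylbenzaldehyde | Cc1cc(O[Si](C)(C)C(C)(C)C)cc(O)c1C=O
F2 | step 4 | 4-(tert-butyldimethylsilyloxy)-2-methoxy-6-methylbenzaldehyde | COc1cc(O[Si](C)(C)C(C)(C)C)cc(C)c1C=O
F3 | step 4 | 4-(tert-butyldimethylsilyloxy)-2-methoxy-6-methylbenzoic acid | COc1cc(O[Si](C)(C)C(C)(C)C)cc(C)c1C(=O)O
F4 | step 14 | orsellinic acid (2,4-dihydroxy-6-methylbenzoic acid) | Cc1cc(O)cc(O)c1C(=O)O
F5 | step 14 | benzyl orsellinate (benzyl 2,4-dihydroxy-6-methylbenzoate) | Cc1cc(O)cc(O)c1C(=O)OCc1ccccc1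
F6 | step 14 | benzyl 4-{[4-({5-acetoxy-2,4-bis(benzyloxy)-6-methylbenzoyl}oxy)-2-hydroxy-6-methylbenzoyl]oxy}-2-hydroxy-6-methylbenzoate | CC(=O)Oc1c(C)c(C(=O)Oc2cc(C)c(C(=O)Oc3cc(C)c(C(=O)OCc4ccccc4)c(O)c3)c(O)c2)c(OCc2ccccc2)cc1OCc1ccccc1
F7 | step 13 | 3-(benzyloxy)-4-formyl-5-methylphenyl 5-acetoxy-2,4-bis(benzyloxy)-6-methylbenzoate | CC(=O)Oc1c(C)c(C(=O)Oc2cc(C)c(C=O)c(OCc3ccccc3)c2)c(OCc2ccccc2)cc1OCc1ccccc1
F8 | step 13 | 4-{[5-acetoxy-2,4-bis(benzyloxy)-6-methylbenzoyl]oxy}-2-(benzyloxy)-6-methylbenzoic acid | CC(=O)Oc1c(C)c(C(=O)Oc2cc(C)c(C(=O)O)c(OCc3ccccc3)c2)c(OCc2ccccc2)cc1OCc1ccccc1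
F9 | step 13 | benzyl 4-{[4-({5-acetoxy-2,4-bis(benzyloxy)-6-methylbenzoyl}oxy)-2-(benzyloxy)-6-methylbenzoyl]oxy}-2-methoxy-6-methylbenzoate | CC(=O)Oc1c(C)c(C(=O)Oc2cc(C)c(C(=O)Oc3cc(C)c(C(=O)OCc4ccccc4)c(OC)c3)c(OCc3ccccc3)c2)c(OCc2ccccc2)cc1OCc1ccccc1
F10 | step 9 | 4,6-bis(benzyloxy)-3-bromo-2-methylphenol | Cc1c(O)c(OCc2ccccc2)cc(OCc2ccccc2)c1Br
F11 | step 9 | 2,4-bis(benzyloxy)-5-hydroxy-6-methylbenzoic acid | Cc1c(O)c(OCc2ccccc2)cc(OCc2ccccc2)c1C(=O)O
A1 | alternative 1 | tert-butyl 5-acetoxy-4-(benzyloxy)-2-hydroxy-6-methylbenzoate | CC(=O)Oc1c(OCc2ccccc2)cc(O)c(C(=O)OC(C)(C)C)c1C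
A2 | alternative 1 | tert-butyl (E)-3-[1-acetoxy-2-(benzyloxy)-4-oxocyclobut-2-en-1-yl]but-2-enoate (racemic) | CC(=O)OC1(/C(C)=C/C(=O)OC(C)(C)C)C(OCc2ccccc2)=CC1=O
A3 | alternative 2 | benzyl 4-{[4-({5-acetoxy-2,4-dihydroxy-6-methylbenzoyl}oxy)-2-hydroxy-6-methylbenzoyl]oxy}-2-hydroxy-6-methylbenzoate | CC(=O)Oc1c(O)cc(O)c(C(=O)Oc2cc(C)c(C(=O)Oc3cc(C)c(C(=O)OCc4ccccc4)c(O)c3)c(O)c2)c1C
A4 | alternative 2 | benzyl lecanorate (benzyl 4-[(2,4-dihydroxy-6-methylbenzoyl)oxy]-2-hydroxy-6-methylbenzoate) | Cc1cc(O)cc(O)c1C(=O)Oc1cc(C)c(C(=O)OCc2ccccc2)c(O)c1
A5 | alternative 2 | 1-(2,2-dimethyl-4-oxo-4H-1,3-dioxin-6-yl)-2,4-dioxopentan-3-yl acetate (racemic) | CC(=O)OC(C(C)=O)C(=O)CC1=CC(=O)OC(C)(C)O1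
A6 | alternative 3 | benzyl 2-(benzyloxy)-4-{[2-hydroxy-6-methyl-4-(triisopropylsilyloxy)benzoyl]oxy}-6-methylbenzoate | Cc1cc(O[Si](C(C)C)(C(C)C)C(C)C)cc(O)c1C(=O)Oc1cc(C)c(C(=O)OCc2ccccc2)c(OCc2ccccc2)c1
A7 | alternative 3 | (ethynyloxy)triisopropylsilane | C#CO[Si](C(C)C)(C(C)C)C(C)C
A8 | alternative 3 | 3-(benzyloxy)-4-[(benzyloxy)carbonyl]-5-methylphenyl (E)-5-diazo-3-methyl-4-oxopent-2-enoate | [N-]=[N+]=CC(=O)/C(C)=C/C(=O)Oc1cc(C)c(C(=O)OCc2ccccc2)c(OCc2ccccc2)c1
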